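How much J stands in this flask at 40 min, and how near saturation is it?

the same everywhere: Z 0.020 M

| charge | Q | remark | time |
|---|---|---|---|
| Monday's | 0.024 M | run made earlier |  |
| Sunday's | 0.054 M | run made earlier |  |
| flask | 0.0360 M |  | 40 min |

| run | time / min | J / % | L / % | Z / % |
|---|---|---|---|---|
| Monday's | 3.00 | 12.2 | 0 | 84.5 |
| Monday's | 8.00 | 27.9 | 1.3 | 67.8 |
| Monday's | 15.0 | 38.0 | 0.3 | 51.4 |
| Monday's | 40.0 | 45.9 | 0 | 31.6 |
| Sunday's | 3.00 | 28.4 | 0 | 67.6 |
| Sunday's | 8.00 | 45.6 | 0 | 38.2 |
| Sunday's | 15.0 | 44.1 | 0 | 22.6 |
| Sunday's | 40.0 | 29.3 | 0 | 5.9 |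

(standard deviation of a reading: 1 percentage point)

- for J the L are counted in
- as a solid, counted per litre of solution: L
- the numbers in the tables scatter by 1 percentage point (one standard deviation)

1. how much J and L together there is at 40 min, in percent of the Z charged
2. concentration of J in solution at 40 min, in percent of saturation

I kept the books on Q, the limiting reagent: it was charged at 1.80 per Z, fewer than the two that a Z takes to pass through both entries below. The first entry is one Q per Z lost, making J. The second is one Q per J lost. Both draw on the same Q, so Q cancels from their ratio. With x the fraction of Z left, J as a fraction of Z charged is x to the power s, minus x, over one minus s. Here s is the rate constant of J with Q over that of Z with Q, and J peaks where s times J equals x.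

Sunday's highest J readings stood at 8.00 min and 15.0 min, so I read the peak as lying between them. I took the mean Z of those readings over the higher J, which gave this selectivity factor as a reading: s = 0.667.

I joined the two runs by taking ln Z at 40 min as straight in Q charged, which left Z at 16.1 %. The rule then gave J 40.5 %. On those two entries my books spent 127 % of Q, in percent of Z, against 180 % charged.

Sunday's reading of 45.6 % of J stood with L 0 %, so I took saturation to lie at or above that reading, and I read Monday's L of 1.3 % as scatter of 1 percentage point. That put my estimate of J at about 88.9 % of saturation or lower.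

The forecast said 41 % and 36 %, holding “so solubility rises as Z drops”.

The flask gave 43.0 % and 86.0 %, the second 50 points above the forecast. At 40.0 min L in this flask stood at 0 %, with J dissolved under a ceiling of 10 mM. The flask's own Z, 16.7 %, put into the rule with s returned 40.9 % of J, beside 43.0 %.

    Z + Q → J (k = 0.0434 L mol⁻¹ s⁻¹)
    Q + J → E (k = 0.0267 L mol⁻¹ s⁻¹)
    Q + E → G (k = 0.0430 L mol⁻¹ s⁻¹)
    L ⇌ J, rate k4*(cs4 - [J]) while solid is left; crystals form when [J] > cs4 (solubility = 10.0 mM, k = 0.0485 s⁻¹)

For the flask with 0.061 M of Q, the same join, carried past Sunday's charge, gave Z 3.99 %, and s gave J 23.1 %. That flask computed to 24.8 %, with Z 3.77 %.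

(The data were generated by integration for substances that don't exist, and the scatter is random.)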